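Whether extra free catalyst repays its cost in the flask turns on the apparent order in free catalyst at 10% conversion. No earlier run moves that charge, so this order can be reckoned but has not been measured.

| flask | starting material | second substrate | free catalyst | impurity | remark |
|---|---|---|---|---|---|
| ash | 1.5 M | 0.75 M | 15 mM | 7 mM | run made earlier |
| birch | 1.5 M | 3 M | 15 mM | 7 mM | run made earlier |
| larch | 3 M | 1.5 M | 15 mM | 7 mM | run made earlier |
| flask | 1.5 M | 1.50 M | 15 mM | 7.0 mM |  |

- ash (time / s: target / %, starting material / %): 10.0: 5.0, 93.4; 15.0: 8.4, 90.6; 25.0: 13.6, 84.1; 40.0: 19.6, 76.9; 60.0: 26.7, 66.1; 120: 45.2, 43.6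
- birch (time / s: target / %, starting material / %): 20.0: 7.6, 91.2; 40.0: 12.8, 82.2; 50.0: 15.4, 78.0; 80.0: 24.4, 67.7; 90.0: 25.3, 63.9; 120: 33.2, 56.1
- larch (time / s: target / %, starting material / %): 10.0: 4.7, 94.0; 25.0: 10.8, 86.9; 50.0: 19.9, 75.2; 80.0: 28.9, 62.1; 120: 40.1, 49.2

(scatter of a reading: 0.5 percentage points)

* apparent order in free catalyst when 10% of the starting material are converted (percent change of the rate of making target for one percent more free catalyst charged)

The first estimate lets each impurity take one free catalyst for good, so that 8.00 mM of the 15 mM charged goes on working. If the rate follows the working catalyst, one percent more charge gives 1.88 percent more rate, and this number is the titration gain, the catalyst charged over the catalyst the impurity leaves.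

That answer goes back against the ash run. Target made per second and per unit of starting material present is 0.00535 s⁻¹ up to 10.0 s and 0.00562 s⁻¹ between 60.0 s and 120 s. With a scatter of 0.5 percentage points on a first reading of 5.0%, these two readings agree within that scatter, so the ash run shows no slowing after its first reading.

The second round takes in the second substrate. Birch, with 3 M of it, starts at 0.00380 s⁻¹ of the charge against 0.00500 s⁻¹ in ash, which suggests that a share of the catalyst is held there. A fixed share of the working catalyst scales the rate and leaves the gain as it stood.

The weak link is "for good": a weak, reversible capture gives an order near 1, and these runs, all with the same impurity charge, do not separate the two cases. With the impurity at 46.7% of the catalyst, this reckoning stays with 1.88.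

The forecast differs: it gives 1.3, within 0.85 to 2, in the words “I lean slightly above 1”, which is below the gain.

The flask gives 1.9.

    second substrate + free catalyst ⇌ catalyst intermediate B (K = 0.590 M⁻¹, k = 1.30 M⁻¹ s⁻¹)
    free catalyst + impurity → spent catalyst (k = 190 M⁻¹ s⁻¹)
    starting material → uncatalysed product (k = 0.00130 s⁻¹)
    catalyst intermediate A → free catalyst + target (k = 25.0 s⁻¹)
    starting material + free catalyst ⇌ catalyst intermediate A (K = 1.20 M⁻¹, k = 0.880 M⁻¹ s⁻¹)
    catalyst intermediate B → free catalyst + second product (k = 1.80 s⁻¹)

In the flask after 0.300 min, impurity stands at 0% of its own charge and spent catalyst at 46.7% of the catalyst charged. The conversion of free catalyst and impurity into spent catalyst is the largest single effect on the order, since the same flask run without that conversion has an order of 1.0. For that run without the conversion, the titration gain predicts a rate at 10% conversion higher by a factor of 1.88, and the run gives a factor of 1.88.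

The readings are simulated for substances that don't exist, noise included.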